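**Plan**

- Retrosynthesis: remove the C8 epoxy ester, then unwind the α-methylene-β-hydroxy-γ-lactone through an exocyclic (Z)-ene-dicarbonyl to a 2-methoxyfuran fused to the ten-membered ring. Cut that furan at C6–C7 and C11–C12 into a 5-methoxyoxazole and a ynoate, then cut C1=C10 (Wittig) and C7–C8 (acetylide).
- Enabling feature: in the lactone ring, C6 and C12 both sit on the ring oxygen and are joined through C7–C11. The five-membered ring is therefore a masked furan whose C6–O–C12 unit is the diene-terminus pair of an oxazole and whose C7–C11 bond is an alkyne; C5 to C8 of the carbocycle is the tether.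
- Forward: an oxazole arm and an (S)-glycerate-derived silyloxy ketone are joined by a Z-selective Wittig reaction and extended to the ynoate. One thermal cycloaddition/cycloreversion then closes the ten-membered carbocycle and the five-membered O-ring together. The furan is opened with singlet oxygen, epoxidised, reduced and lactonised, the epoxide is opened to the carbinol and exo-methylene, and C8 is esterified.
- Stereochemistry: C9 comes from the (S)-glycerate chiron, C8 from Felkin–Anh acetylide addition, C7 from nucleophilic epoxidation anti to the C8 silyloxy group, and C6 from chelation-controlled hydride delivery. The side-chain epoxide comes from Sharpless epoxidation with D-(−)-diethyl tartrate; C4=C5 (E) from syn-carboalumination and C1=C10 (Z) from the α-silyloxy ketone Wittig.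

Key step: step 11

Assumption: atoms are referred to by germacranolide numbering (ring C1–C10, lactone C11–C13 with C6–O–C12); compounds 1, 4, 9, 18 and 33 are taken as commercial.

**Route**

Step 1
Reactants: 1 5-chloropent-1-yne
Product: 3 (E)-5-chloro-1-iodo-2-methylpent-1-ene, via vinylalane 2 (not isolated)
Conditions: Me3Al, Cp2ZrCl2 (cat.), CH2Cl2, 0 °C to rt; then I2, THF, −30 °C
Reagents that add atoms: trimethylaluminium C[Al](C)C; iodine II
Why: Zirconium-catalysed syn-carboalumination (Negishi) of the terminal alkyne followed by iodinolysis with retention should fix the E geometry of the future C4=C5 bond, the alkyl chloride being inert to Me3Al.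

Step 2
Reactants: 3 (E)-5-chloro-1-iodo-2-methylpent-1-ene; 4 L-alanine methyl ester hydrochloride
Product: 5 methyl N-[(2E)-6-chloro-3-methylhex-2-enoyl]-L-alaninate
Conditions: CO (1 atm), Pd(PPh3)4 (cat.), Et3N, DMF, 60 °C
Reagents that add atoms: carbon monoxide [C-]#[O+]
Why: Palladium-catalysed aminocarbonylation of the vinyl iodide (oxidative addition, CO insertion, acyl transfer to the amine) should give the (E)-enamide with retention of geometry and brings in C6 as a carbonyl carbon.

Step 3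
Reactants: 5 methyl N-[(2E)-6-chloro-3-methylhex-2-enoyl]-L-alaninate
Product: 6 2-[(1E)-5-chloro-2-methylpent-1-en-1-yl]-5-methoxy-4-methyl-1,3-oxazole
Conditions: PPh3, I2, Et3N, CH2Cl2, 0 °C to rt
Reagents that add atoms: none
Why: Cyclodehydration of the N-acyl α-amino ester (Robinson–Gabriel type, amide oxygen activated as the oxyphosphonium salt) should give the 5-methoxyoxazole, the alanine stereocentre becoming sp2 and the alkene staying untouched.

Step 4
Reactants: 6 2-[(1E)-5-chloro-2-methylpent-1-en-1-yl]-5-methoxy-4-methyl-1,3-oxazole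
Product: 8 [(4E)-5-(5-methoxy-4-methyl-1,3-oxazol-2-yl)-4-methylpent-4-en-1-yl]triphenylphosphonium iodide, via alkyl iodide 7 (not isolated)
Conditions: NaI, PPh3, MeCN, 80 °C
Reagents that add atoms: triphenylphosphine c1ccc(cc1)P(c1ccccc1)c1ccccc1; sodium iodide [Na+].[I-]
Why: Finkelstein exchange followed by SN2 quaternisation of PPh3 at the primary carbon should give the phosphonium salt, the weakly basic oxazole nitrogen being no competitor.

Step 5
Reactants: 9 methyl (4S)-2,2-dimethyl-1,3-dioxolane-4-carboxylate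
Product: 10 methyl (2S)-2,3-dihydroxypropanoate
Conditions: Dowex 50W (H+ form), MeOH–H2O, rt
Reagents that add atoms: none
Why: Acid-catalysed acetonide (ketal) hydrolysis frees the diol without touching the stereocentre that becomes C9.

Step 6
Reactants: 10 methyl (2S)-2,3-dihydroxypropanoate
Product: 12 methyl (2S)-2-(tert-butyldimethylsilyloxy)-3-(triethylsilyloxy)propanoate, via mono-TES ether 11 (not isolated)
Conditions: Et3SiCl, imidazole, CH2Cl2, −78 to −20 °C; then t-BuMe2SiOTf, 2,6-lutidine, −78 to 0 °C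
Reagents that add atoms: chlorotriethylsilane CC[Si](Cl)(CC)CC; tert-butyldimethylsilyl trifluoromethanesulfonate CC(C)(C)[Si](C)(C)OS(=O)(=O)C(F)(F)F
Why: Sequential silylation exploits the higher rate of the primary hydroxyl towards the chlorosilane, the secondary hydroxyl then taking the more reactive silyl triflate, so the two oxygens are differentiated in one flask.

Step 7
Reactants: 12 methyl (2S)-2-(tert-butyldimethylsilyloxy)-3-(triethylsilyloxy)propanoate
Product: 14 (3S)-3-(tert-butyldimethylsilyloxy)-4-(triethylsilyloxy)butan-2-one, via Weinreb amide 13 (not isolated)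
Conditions: MeNHOMe·HCl, MeMgBr (excess), THF, −20 to 0 °C
Reagents that add atoms: methylmagnesium bromide C[Mg]Br
Why: The ester is converted in situ into the Weinreb amide, whose magnesium chelate accepts one methyl only (Weinreb ketone synthesis), so the methyl ketone should form without over-addition or epimerisation of the α-silyloxy centre.

Step 8
Reactants: 8 [(4E)-5-(5-methoxy-4-methyl-1,3-oxazol-2-yl)-4-methylpent-4-en-1-yl]triphenylphosphonium iodide; 14 (3S)-3-(tert-butyldimethylsilyloxy)-4-(triethylsilyloxy)butan-2-one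
Product: 16 2-[(1E,5Z,7R)-7-(tert-butyldimethylsilyloxy)-2,6-dimethyl-8-(triethylsilyloxy)octa-1,5-dien-1-yl]-5-methoxy-4-methyl-1,3-oxazole, via phosphorus ylide 15 (not isolated)
Conditions: NaN(SiMe3)2, THF, −78 °C; then 14, −78 °C to rt
Reagents that add atoms: none
Why: Wittig olefination of an α-silyloxy methyl ketone with a non-stabilised ylide should be Z-selective (kinetic oxaphosphetane with the ylide chain syn to the oxygenated carbon), setting the C1=C10 geometry with C2 and C9 cis.

Step 9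
Reactants: 16 2-[(1E,5Z,7R)-7-(tert-butyldimethylsilyloxy)-2,6-dimethyl-8-(triethylsilyloxy)octa-1,5-dien-1-yl]-5-methoxy-4-methyl-1,3-oxazole
Product: 17 (2R,3Z,7E)-2-(tert-butyldimethylsilyloxy)-8-(5-methoxy-4-methyl-1,3-oxazol-2-yl)-3,7-dimethylocta-3,7-dienal
Conditions: (COCl)2, DMSO, CH2Cl2, −78 to −30 °C; then Et3N, −78 to 0 °C
Reagents that add atoms: none
Why: Under Swern conditions a primary triethylsilyl ether is cleaved and oxidised directly to the aldehyde while the secondary TBS ether survives, and low temperature limits epimerisation of the α-silyloxy aldehyde.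

Step 10
Reactants: 17 (2R,3Z,7E)-2-(tert-butyldimethylsilyloxy)-8-(5-methoxy-4-methyl-1,3-oxazol-2-yl)-3,7-dimethylocta-3,7-dienal; 18 methyl prop-2-ynoate
Product: 21 methyl (4S,5R,6Z,10E)-5-(tert-butyldimethylsilyloxy)-11-(5-methoxy-4-methyl-1,3-oxazol-2-yl)-6,10-dimethyl-4-(triethylsilyloxy)undeca-6,10-dien-2-ynoate, via lithium acetylide 19 (not isolated), via lithium alkoxide 20 (not isolated)
Conditions: LiN(SiMe3)2, THF, −78 °C; then 17; then Et3SiOTf, −78 to 0 °C
Reagents that add atoms: triethylsilyl trifluoromethanesulfonate CC[Si](CC)(CC)OS(=O)(=O)C(F)(F)F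
Why: Addition of the lithium acetylide to the α-silyloxy aldehyde should follow the Felkin–Anh (non-chelation) model and give the anti C8/C9 relationship, and the alkoxide is silylated in the same flask.

Step 11
Reactants: 21 methyl (4S,5R,6Z,10E)-5-(tert-butyldimethylsilyloxy)-11-(5-methoxy-4-methyl-1,3-oxazol-2-yl)-6,10-dimethyl-4-(triethylsilyloxy)undeca-6,10-dien-2-ynoate
Product: 23 methyl (4S,5R,6Z,10E)-5-(tert-butyldimethylsilyloxy)-2-methoxy-6,10-dimethyl-4-(triethylsilyloxy)-4,5,8,9-tetrahydrocyclodeca[b]furan-3-carboxylate, via bicyclic cycloadduct 22 (not isolated)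
Conditions: PhMe (0.002 M), 110 °C
Reagents that add atoms: none
Why: Proposed new method: the 5-methoxyoxazole acts as a cyclic 2-azadiene whose termini are C6 (oxazole C2) and C12 (oxazole C5, carrying OMe); it adds across the ester-activated C7≡C11 triple bond in an intramolecular [4+2] cycloaddition to the 7-oxa-2-azanorbornadiene 22, which at once loses acetonitrile by retro-[4+2] to the aromatic 2-methoxyfuran, the closest known reaction type being the intramolecular oxazole–alkyne Diels–Alder/cycloreversion furan synthesis, established for tethers closing five- and six-membered rings and extended here to a ten-membered one. The carbocycle closes as an ortho-fused ring through the eight-carbon tether (C5 to C8) that joins diene terminus C6 to dienophile carbon C7, and the five-membered O-ring arises by extrusion of the N=C(Me) bridge from the six-membered ring of 22. No lasting stereocentre is formed, since both bridgeheads of 22 become sp2, and C8, C9 and both olefin geometries are spectators. Regioselectivity is secured twice, by the tether (the other orientation would need a meta-bridged eleven-membered ring) and by polarity (nucleophilic oxazole C2 bonds to the ynoate β-carbon C7, C5(OMe) to the α-carbon C11). Chemoselectivity rests on the ynoate being the only electron-poor π bond, with the two trisubstituted alkenes pre-folding the chain and high dilution suppressing intermolecular cycloaddition. Loss of MeCN makes the step irreversible, and 110 °C is held below the range where Cope isomerisation of the 1,5-diene is expected to compete.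

Step 12
Reactants: 23 methyl (4S,5R,6Z,10E)-5-(tert-butyldimethylsilyloxy)-2-methoxy-6,10-dimethyl-4-(triethylsilyloxy)-4,5,8,9-tetrahydrocyclodeca[b]furan-3-carboxylate
Product: 25 [(4S,5R,6Z,10E)-5-(tert-butyldimethylsilyloxy)-2-methoxy-6,10-dimethyl-4-(triethylsilyloxy)-4,5,8,9-tetrahydrocyclodeca[b]furan-3-yl]methyl 2,2-dimethylpropanoate, via aluminium alkoxide 24 (not isolated)
Conditions: i-Bu2AlH, CH2Cl2, −78 °C; then pyridine, DMAP (cat.), t-BuCOCl, −78 to 0 °C
Reagents that add atoms: pivaloyl chloride CC(C)(C)C(Cl)=O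
Why: i-Bu2AlH reduces the only ester to the primary aluminium alkoxide, which is acylated in situ (reductive acylation), so the acid-sensitive 2-methoxy-3-furylmethanol is never handled and C13 now carries the leaving group needed in step 16.

Step 13
Reactants: 25 [(4S,5R,6Z,10E)-5-(tert-butyldimethylsilyloxy)-2-methoxy-6,10-dimethyl-4-(triethylsilyloxy)-4,5,8,9-tetrahydrocyclodeca[b]furan-3-yl]methyl 2,2-dimethylpropanoate
Product: 27 methyl (2Z)-2-[(2S,3R,4Z,8E)-3-(tert-butyldimethylsilyloxy)-4,8-dimethyl-10-oxo-2-(triethylsilyloxy)cyclodeca-4,8-dien-1-ylidene]-3-(pivaloyloxy)propanoate, via furan endoperoxide 26 (not isolated)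
Conditions: O2, hν, tetraphenylporphyrin (cat.), CH2Cl2, −78 °C; then Me2S, −78 °C to rt
Reagents that add atoms: oxygen O=O
Why: The electron-rich 2-methoxyfuran should take up singlet oxygen by [4+2] cycloaddition far faster than the trisubstituted alkenes undergo ene reaction, and reduction of the endoperoxide unmasks the (Z)-ene-dicarbonyl with C6 as ketone and C12 as methyl ester held cis.

Step 14
Reactants: 27 methyl (2Z)-2-[(2S,3R,4Z,8E)-3-(tert-butyldimethylsilyloxy)-4,8-dimethyl-10-oxo-2-(triethylsilyloxy)cyclodeca-4,8-dien-1-ylidene]-3-(pivaloyloxy)propanoate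
Product: 28 methyl (2S,3R,4R,5R,6Z,10E)-5-(tert-butyldimethylsilyloxy)-6,10-dimethyl-12-oxo-2-[(pivaloyloxy)methyl]-4-(triethylsilyloxy)-1-oxaspiro[2.9]dodeca-6,10-diene-2-carboxylate
Conditions: t-BuOOH, benzyltrimethylammonium hydroxide (cat.), THF, 0 °C
Reagents that add atoms: tert-butyl hydroperoxide CC(C)(C)OO
Why: Weitz–Scheffer nucleophilic epoxidation should touch only the doubly activated tetrasubstituted alkene, and with the C8–H eclipsing the alkene to minimise A(1,3) strain the peroxide should add anti to the C8–OSiEt3 bond (Felkin–Anh), which sets C7 (and transiently C11).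

Step 15
Reactants: 28 methyl (2S,3R,4R,5R,6Z,10E)-5-(tert-butyldimethylsilyloxy)-6,10-dimethyl-12-oxo-2-[(pivaloyloxy)methyl]-4-(triethylsilyloxy)-1-oxaspiro[2.9]dodeca-6,10-diene-2-carboxylate
Product: 30 7,11-epoxy-13-(pivaloyloxy)-9-(tert-butyldimethylsilyloxy)-8-(triethylsilyloxy)germacra-1(10)Z,4E-dien-12,6-olide (configuration at C6 to C9 as in 38; oxirane cis-fused to the lactone), via hydroxy ester 29 (not isolated)
Conditions: Zn(BH4)2, Et2O, −30 to 0 °C
Reagents that add atoms: none
Why: Zinc chelation between the C6 carbonyl and the oxirane oxygen should direct hydride to the face opposite the silyloxy-bearing C8 (chelation-controlled 1,2-reduction of the enone), setting C6, and the resulting alkoxide closes onto the cis ester to give the γ-lactone.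

Step 16
Reactants: 30 7,11-epoxy-13-(pivaloyloxy)-9-(tert-butyldimethylsilyloxy)-8-(triethylsilyloxy)germacra-1(10)Z,4E-dien-12,6-olide
Product: 31 (6R,7R,8R,9R)-9-(tert-butyldimethylsilyloxy)-7-hydroxy-8-(triethylsilyloxy)germacra-1(10)Z,4E,11(13)-trien-12,6-olide
Conditions: SmI2, THF, −78 °C
Reagents that add atoms: none
Why: SmI2 cleaves the Cα–O bond of the α,β-epoxy lactone (reductive opening of α,β-epoxy esters) and the samarium enolate expels the β-pivalate (E1cB), which should deliver the tertiary C7 alcohol with retention and the exocyclic methylene in one operation.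

Step 17
Reactants: 31 (6R,7R,8R,9R)-9-(tert-butyldimethylsilyloxy)-7-hydroxy-8-(triethylsilyloxy)germacra-1(10)Z,4E,11(13)-trien-12,6-olide
Product: 32 9-(tert-butyldimethylsilyloxy)-7,8-dihydroxygermacra-1(10)Z,4E,11(13)-trien-12,6-olide (configuration as in 38)
Conditions: pyridinium p-toluenesulfonate, MeOH–CH2Cl2, 0 °C
Reagents that add atoms: none
Why: Acid-catalysed methanolysis removes the secondary triethylsilyl ether much faster than the TBS ether, freeing only the C8 hydroxyl.

Step 18
Reactants: 33 (E)-2-methylbut-2-en-1-ol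
Product: 34 [(2R,3R)-2,3-dimethyloxiran-2-yl]methanol
Conditions: Ti(Oi-Pr)4 (cat.), diethyl D-(−)-tartrate, t-BuOOH, 4 Å molecular sieves, CH2Cl2, −20 °C
Reagents that add atoms: tert-butyl hydroperoxide CC(C)(C)OO
Why: Sharpless asymmetric epoxidation of the (E)-allylic alcohol with the D-(−)-tartrate should deliver oxygen to the face that gives the (2R,3R)-epoxy alcohol, setting both side-chain stereocentres with the methyl groups cis.

Step 19
Reactants: 34 [(2R,3R)-2,3-dimethyloxiran-2-yl]methanol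
Product: 35 (2S,3R)-2,3-dimethyloxirane-2-carboxylic acid
Conditions: RuCl3 (cat.), NaIO4, MeCN–EtOAc–H2O, rt
Reagents that add atoms: water O
Why: Catalytically generated RuO4 oxidises the primary alcohol through the aldehyde hydrate to the acid without touching the epoxide or its stereocentres.

Step 20
Reactants: 32 9-(tert-butyldimethylsilyloxy)-7,8-dihydroxygermacra-1(10)Z,4E,11(13)-trien-12,6-olide; 35 (2S,3R)-2,3-dimethyloxirane-2-carboxylic acid
Product: 37 9-(tert-butyldimethylsilyloxy)-8-[(2S,3R)-2,3-dimethyloxirane-2-carbonyloxy]-7-hydroxygermacra-1(10)Z,4E,11(13)-trien-12,6-olide (configuration as in 38), via mixed anhydride 36 (not isolated)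
Conditions: 2,4,6-trichlorobenzoyl chloride, Et3N, THF, rt; then 32, DMAP, PhMe, rt to 40 °C
Reagents that add atoms: none
Why: Yamaguchi esterification (mixed 2,4,6-trichlorobenzoic anhydride, acyl transfer by DMAP) should acylate the secondary C8 hydroxyl while the tertiary C7 hydroxyl stays free, and no stereocentre is touched.

Step 21
Reactants: 37 9-(tert-butyldimethylsilyloxy)-8-[(2S,3R)-2,3-dimethyloxirane-2-carbonyloxy]-7-hydroxygermacra-1(10)Z,4E,11(13)-trien-12,6-olide
Product: 38 (6R,7R,8R,9R)-8-[(2S,3R)-2,3-dimethyloxirane-2-carbonyloxy]-7,9-dihydroxygermacra-1(10)Z,4E,11(13)-trien-12,6-olide (CNP0420662.1)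
Conditions: HF·pyridine, pyridine, THF, 0 °C to rt
Reagents that add atoms: none
Why: Fluoride cleavage of the TBS ether under buffered conditions should free the C9 hydroxyl without opening the epoxide or adding to the α-methylene lactone.

**Compound list**

1 | 5-chloropent-1-yne | C#CCCCCl | starting material
2 | (E)-(5-chloro-2-methylpent-1-en-1-yl)dimethylalane | C[Al](C)/C=C(\C)CCCCl | intermediate
3 | (E)-5-chloro-1-iodo-2-methylpent-1-ene | I/C=C(\C)CCCCl | intermediate
4 | L-alanine methyl ester hydrochloride | C[C@H]([NH3+])C(=O)OC.[Cl-] | starting material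
5 | methyl N-[(2E)-6-chloro-3-methylhex-2-enoyl]-L-alaninate | C[C@H](NC(=O)/C=C(\C)CCCCl)C(=O)OC | intermediate
6 | 2-[(1E)-5-chloro-2-methylpent-1-en-1-yl]-5-methoxy-4-methyl-1,3-oxazole | COc1oc(/C=C(\C)CCCCl)nc1C | intermediate
7 | 2-[(1E)-5-iodo-2-methylpent-1-en-1-yl]-5-methoxy-4-methyl-1,3-oxazole | COc1oc(/C=C(\C)CCCI)nc1C | intermediate
8 | [(4E)-5-(5-methoxy-4-methyl-1,3-oxazol-2-yl)-4-methylpent-4-en-1-yl]triphenylphosphonium iodide | COc1oc(/C=C(\C)CCC[P+](c2ccccc2)(c2ccccc2)c2ccccc2)nc1C.[I-] | intermediate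
9 | methyl (4S)-2,2-dimethyl-1,3-dioxolane-4-carboxylate | COC(=O)[C@H]1OC(C)(C)OC1 | starting material
10 | methyl (2S)-2,3-dihydroxypropanoate | COC(=O)[C@@H](O)CO | intermediate
11 | methyl (2S)-2-hydroxy-3-(triethylsilyloxy)propanoate | COC(=O)[C@@H](O)CO[Si](CC)(CC)CC | intermediate
12 | methyl (2S)-2-(tert-butyldimethylsilyloxy)-3-(triethylsilyloxy)propanoate | COC(=O)[C@@H](O[Si](C)(C)C(C)(C)C)CO[Si](CC)(CC)CC | intermediate
13 | (2S)-2-(tert-butyldimethylsilyloxy)-N-methoxy-N-methyl-3-(triethylsilyloxy)propanamide | CON(C)C(=O)[C@@H](O[Si](C)(C)C(C)(C)C)CO[Si](CC)(CC)CC | intermediate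
14 | (3S)-3-(tert-butyldimethylsilyloxy)-4-(triethylsilyloxy)butan-2-one | CC(=O)[C@@H](O[Si](C)(C)C(C)(C)C)CO[Si](CC)(CC)CC | intermediate
15 | [(4E)-5-(5-methoxy-4-methyl-1,3-oxazol-2-yl)-4-methylpent-4-en-1-ylidene]triphenylphosphorane | COc1oc(/C=C(\C)CCC=P(c2ccccc2)(c2ccccc2)c2ccccc2)nc1C | intermediate
16 | 2-[(1E,5Z,7R)-7-(tert-butyldimethylsilyloxy)-2,6-dimethyl-8-(triethylsilyloxy)octa-1,5-dien-1-yl]-5-methoxy-4-methyl-1,3-oxazole | COc1oc(/C=C(\C)CC/C=C(/C)[C@@H](O[Si](C)(C)C(C)(C)C)CO[Si](CC)(CC)CC)nc1C | intermediate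
17 | (2R,3Z,7E)-2-(tert-butyldimethylsilyloxy)-8-(5-methoxy-4-methyl-1,3-oxazol-2-yl)-3,7-dimethylocta-3,7-dienal | COc1oc(/C=C(\C)CC/C=C(/C)[C@@H](O[Si](C)(C)C(C)(C)C)C=O)nc1C | intermediate
18 | methyl prop-2-ynoate | C#CC(=O)OC | starting material
19 | methyl 3-lithioprop-2-ynoate | [Li]C#CC(=O)OC | intermediate
20 | lithium (4S,5R,6Z,10E)-5-(tert-butyldimethylsilyloxy)-1-methoxy-11-(5-methoxy-4-methyl-1,3-oxazol-2-yl)-6,10-dimethyl-1-oxoundeca-6,10-dien-2-yn-4-olate | COc1oc(/C=C(\C)CC/C=C(/C)[C@@H](O[Si](C)(C)C(C)(C)C)[C@@H](O[Li])C#CC(=O)OC)nc1C | intermediate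
21 | methyl (4S,5R,6Z,10E)-5-(tert-butyldimethylsilyloxy)-11-(5-methoxy-4-methyl-1,3-oxazol-2-yl)-6,10-dimethyl-4-(triethylsilyloxy)undeca-6,10-dien-2-ynoate | COc1oc(/C=C(\C)CC/C=C(/C)[C@@H](O[Si](C)(C)C(C)(C)C)[C@@H](O[Si](CC)(CC)CC)C#CC(=O)OC)nc1C | intermediate
22 | 7-oxa-2-azabicyclo[2.2.1]hepta-2,5-diene cycloadduct of 21 (bridgeheads C6 and C12(OMe), N=C(Me) bridge, C7=C11 bridge carrying CO2Me; bridgehead configuration undefined) | COC12OC3(/C=C(\C)CC/C=C(/C)[C@@H](O[Si](C)(C)C(C)(C)C)[C@@H](O[Si](CC)(CC)CC)C3=C1C(=O)OC)N=C2C | intermediate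
23 | methyl (4S,5R,6Z,10E)-5-(tert-butyldimethylsilyloxy)-2-methoxy-6,10-dimethyl-4-(triethylsilyloxy)-4,5,8,9-tetrahydrocyclodeca[b]furan-3-carboxylate | COc1oc2/C=C(\C)CC/C=C(/C)[C@@H](O[Si](C)(C)C(C)(C)C)[C@@H](O[Si](CC)(CC)CC)c2c1C(=O)OC | intermediate
24 | diisobutylaluminium alkoxide of the 3-(hydroxymethyl)furan derived from 23 | COc1oc2/C=C(\C)CC/C=C(/C)[C@@H](O[Si](C)(C)C(C)(C)C)[C@@H](O[Si](CC)(CC)CC)c2c1CO[Al](CC(C)C)CC(C)C | intermediate
25 | [(4S,5R,6Z,10E)-5-(tert-butyldimethylsilyloxy)-2-methoxy-6,10-dimethyl-4-(triethylsilyloxy)-4,5,8,9-tetrahydrocyclodeca[b]furan-3-yl]methyl 2,2-dimethylpropanoate | COc1oc2/C=C(\C)CC/C=C(/C)[C@@H](O[Si](C)(C)C(C)(C)C)[C@@H](O[Si](CC)(CC)CC)c2c1COC(=O)C(C)(C)C | intermediate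
26 | 2,5-endoperoxide of furan 25 (peroxide bridge between the methoxy-bearing carbon and C6; configuration at the bridgeheads undefined) | COC12OOC3(/C=C(\C)CC/C=C(/C)[C@@H](O[Si](C)(C)C(C)(C)C)[C@@H](O[Si](CC)(CC)CC)C3=C1COC(=O)C(C)(C)C)O2 | intermediate
27 | methyl (2Z)-2-[(2S,3R,4Z,8E)-3-(tert-butyldimethylsilyloxy)-4,8-dimethyl-10-oxo-2-(triethylsilyloxy)cyclodeca-4,8-dien-1-ylidene]-3-(pivaloyloxy)propanoate | O=C1/C=C(\C)CC/C=C(/C)[C@@H](O[Si](C)(C)C(C)(C)C)[C@@H](O[Si](CC)(CC)CC)/C1=C(\COC(=O)C(C)(C)C)C(=O)OC | intermediate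
28 | methyl (2S,3R,4R,5R,6Z,10E)-5-(tert-butyldimethylsilyloxy)-6,10-dimethyl-12-oxo-2-[(pivaloyloxy)methyl]-4-(triethylsilyloxy)-1-oxaspiro[2.9]dodeca-6,10-diene-2-carboxylate (oxirane oxygen anti to the C8 silyloxy group; ketone carbon and CO2Me cis on the oxirane) | O=C1/C=C(\C)CC/C=C(/C)[C@@H](O[Si](C)(C)C(C)(C)C)[C@@H](O[Si](CC)(CC)CC)[C@]12O[C@]2(COC(=O)C(C)(C)C)C(=O)OC | intermediate
29 | 12-hydroxy analogue of 28 (C6 carbinol with the configuration of 38) | O[C@@H]1/C=C(\C)CC/C=C(/C)[C@@H](O[Si](C)(C)C(C)(C)C)[C@@H](O[Si](CC)(CC)CC)[C@]12O[C@]2(COC(=O)C(C)(C)C)C(=O)OC | intermediate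
30 | 7,11-epoxy-13-(pivaloyloxy)-9-(tert-butyldimethylsilyloxy)-8-(triethylsilyloxy)germacra-1(10)Z,4E-dien-12,6-olide (C6 to C9 as in 38; oxirane cis-fused to the lactone) | CC(C)(C)C(=O)OC[C@@]13C(=O)O[C@@H]2/C=C(\C)CC/C=C(/C)[C@@H](O[Si](C)(C)C(C)(C)C)[C@@H](O[Si](CC)(CC)CC)[C@@]12O3 | intermediate
31 | (6R,7R,8R,9R)-9-(tert-butyldimethylsilyloxy)-7-hydroxy-8-(triethylsilyloxy)germacra-1(10)Z,4E,11(13)-trien-12,6-olide | C=C1C(=O)O[C@@H]2/C=C(\C)CC/C=C(/C)[C@@H](O[Si](C)(C)C(C)(C)C)[C@@H](O[Si](CC)(CC)CC)[C@@]12O | intermediate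
32 | 9-(tert-butyldimethylsilyloxy)-7,8-dihydroxygermacra-1(10)Z,4E,11(13)-trien-12,6-olide (configuration as in 38) | C=C1C(=O)O[C@@H]2/C=C(\C)CC/C=C(/C)[C@@H](O[Si](C)(C)C(C)(C)C)[C@@H](O)[C@@]12O | intermediate
33 | (E)-2-methylbut-2-en-1-ol | C/C=C(\C)CO | starting material
34 | [(2R,3R)-2,3-dimethyloxiran-2-yl]methanol | OC[C@@]1(C)O[C@@H]1C | intermediate
35 | (2S,3R)-2,3-dimethyloxirane-2-carboxylic acid | OC(=O)[C@@]1(C)O[C@@H]1C | intermediate
36 | (2S,3R)-2,3-dimethyloxirane-2-carboxylic 2,4,6-trichlorobenzoic anhydride | O=C(OC(=O)c1c(Cl)cc(Cl)cc1Cl)[C@@]1(C)O[C@@H]1C | intermediate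
37 | 9-(tert-butyldimethylsilyloxy)-8-[(2S,3R)-2,3-dimethyloxirane-2-carbonyloxy]-7-hydroxygermacra-1(10)Z,4E,11(13)-trien-12,6-olide (configuration as in 38) | C=C1C(=O)O[C@@H]2/C=C(\C)CC/C=C(/C)[C@@H](O[Si](C)(C)C(C)(C)C)[C@@H](OC(=O)[C@@]3(C)O[C@@H]3C)[C@@]12O | intermediate
38 | (6R,7R,8R,9R)-8-[(2S,3R)-2,3-dimethyloxirane-2-carbonyloxy]-7,9-dihydroxygermacra-1(10)Z,4E,11(13)-trien-12,6-olide (CNP0420662.1) | C=C1C(=O)O[C@@H]2/C=C(\C)CC/C=C(/C)[C@@H](O)[C@@H](OC(=O)[C@@]3(C)O[C@@H]3C)[C@@]12O | target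

**Step count and risks**

Total step count: 21. Longest linear sequence: 16 steps (steps 1–4, 8–17, 20, 21).

Steps most likely to fail:

Step 11 (Proposed new method). The ten-membered ring closure may lose out to intermolecular cycloaddition and oligomerisation, the strained transition state may not be reached at a temperature the product tolerates, or the product 1,5-diene may isomerise by Cope rearrangement. The fallback uses known chemistry, sets out from 16 and 18 and comes back at 23. Compound 18 is iodinated (N-iodosuccinimide, AgNO3 cat., acetone) to methyl 3-iodoprop-2-ynoate F1. Heating 16 with F1 in toluene gives, by intermolecular oxazole–alkynoate [4+2]/retro-[4+2] with the same polarity control, methyl 4-iodo-2-methoxy-5-[(1E,5Z,7R)-7-(tert-butyldimethylsilyloxy)-2,6-dimethyl-8-(triethylsilyloxy)octa-1,5-dien-1-yl]furan-3-carboxylate F2. Swern oxidation of its primary triethylsilyl ether gives the iodofuran aldehyde F3. The ring is then closed at C7–C8 by intramolecular Nozaki–Hiyama–Kishi coupling (CrCl2, NiCl2 cat., DMSO, high dilution) to the macrocyclic furylcarbinol F4, expected anti by Felkin–Anh control, and Et3SiOTf/2,6-lutidine converts F4 into 23.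

Step 14. Poor facial selectivity of peroxide attack on the exocyclic alkene, or loss of pivalate by addition–elimination, would erode the C7 configuration. The fallback sets out from 27 and comes back at 31. Zn dust in AcOH removes the γ-pivaloyloxy group reductively to give the deconjugated α-methylene keto ester F5 (C7–H). KN(SiMe3)2 followed by (camphorsulfonyl)oxaziridine, with the reagent enantiomer chosen for the C7 face, hydroxylates the dienolate at its α-carbon to the tertiary α-hydroxy ketone F6. Zn(BH4)2 then reduces the C6 ketone under chelation control and the alkoxide lactonises to 31.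

Step 15. Hydride delivery from the other face of the C6 ketone, imposed by the macrocycle and not by the chelate, would give the C6 epimer. The fallback sets out from 28 and comes back at 30. Reduction with NaBH4/CeCl3 and lactonisation give the 6-epi epoxy lactone F7. Saponification with LiOH gives the hydroxy acid F8, handled as its triethylammonium salt. Mitsunobu lactonisation (PPh3, diisopropyl azodicarboxylate, PhMe) activates the C6 hydroxyl and closes the lactone with inversion at C6 to give 30.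

**Further compounds**

F1 | step 11 | methyl 3-iodoprop-2-ynoate | COC(=O)C#CI
F2 | step 11 | methyl 4-iodo-2-methoxy-5-[(1E,5Z,7R)-7-(tert-butyldimethylsilyloxy)-2,6-dimethyl-8-(triethylsilyloxy)octa-1,5-dien-1-yl]furan-3-carboxylate | COc1oc(/C=C(\C)CC/C=C(/C)[C@@H](O[Si](C)(C)C(C)(C)C)CO[Si](CC)(CC)CC)c(I)c1C(=O)OC
F3 | step 11 | methyl 5-[(1E,5Z,7R)-7-(tert-butyldimethylsilyloxy)-2,6-dimethyl-8-oxoocta-1,5-dien-1-yl]-4-iodo-2-methoxyfuran-3-carboxylate | COc1oc(/C=C(\C)CC/C=C(/C)[C@@H](O[Si](C)(C)C(C)(C)C)C=O)c(I)c1C(=O)OC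
F4 | step 11 | methyl (4S,5R,6Z,10E)-5-(tert-butyldimethylsilyloxy)-4-hydroxy-2-methoxy-6,10-dimethyl-4,5,8,9-tetrahydrocyclodeca[b]furan-3-carboxylate | COc1oc2/C=C(\C)CC/C=C(/C)[C@@H](O[Si](C)(C)C(C)(C)C)[C@@H](O)c2c1C(=O)OC
F5 | step 14 | methyl 2-[(2S,3R,4Z,8E)-3-(tert-butyldimethylsilyloxy)-4,8-dimethyl-10-oxo-2-(triethylsilyloxy)cyclodeca-4,8-dien-1-yl]prop-2-enoate (C1 of the ring undefined) | O=C1/C=C(\C)CC/C=C(/C)[C@@H](O[Si](C)(C)C(C)(C)C)[C@@H](O[Si](CC)(CC)CC)C1C(=C)C(=O)OC
F6 | step 14 | methyl 2-[(2R,3R,4Z,8E)-3-(tert-butyldimethylsilyloxy)-1-hydroxy-4,8-dimethyl-10-oxo-2-(triethylsilyloxy)cyclodeca-4,8-dien-1-yl]prop-2-enoate (C1 carbinol with the C7 configuration of 38) | O=C1/C=C(\C)CC/C=C(/C)[C@@H](O[Si](C)(C)C(C)(C)C)[C@@H](O[Si](CC)(CC)CC)[C@@]1(O)C(=C)C(=O)OC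
F7 | step 15 | 6-epimer of epoxy lactone 30 | CC(C)(C)C(=O)OC[C@@]13C(=O)O[C@H]2/C=C(\C)CC/C=C(/C)[C@@H](O[Si](C)(C)C(C)(C)C)[C@@H](O[Si](CC)(CC)CC)[C@@]12O3
F8 | step 15 | 6-epi hydroxy acid from F7 (oxirane-2-carboxylic acid with free C6 hydroxyl) | O[C@H]1/C=C(\C)CC/C=C(/C)[C@@H](O[Si](C)(C)C(C)(C)C)[C@@H](O[Si](CC)(CC)CC)[C@]12O[C@]2(COC(=O)C(C)(C)C)C(=O)O
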